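**Retrosynthetic overview**

1. Cyclohexene numbering: C1 (methyl-bearing), C2, C3 (acyl-resorcinol ring), C4 (aroyl), C5 (resorcinol ring), C6. Target ⇐ cleavage of eight MOM ethers ⇐ Claisen–Schmidt condensation of a ring-bound acetyl group with 2,4-bis(methoxymethoxy)benzaldehyde.
2. Cyclohexene ring ⇐ ring-closing metathesis (C1=C2) of an acyclic propenyl/methallyl ketone; aroyl group ⇐ aryllithium + carboxylic acid.
3. Key step: C3–C4 bond with both stereocentres ⇐ Ireland–Claisen rearrangement of an (R,E)-allylic ester (chirality transfer from (R)-but-3-yn-2-ol).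
4. C5 stereocentre ⇐ trans conjugate arylation of (S)-parasorbic acid (from (S)-pent-4-en-2-ol); the lactone carbinol carbon is then oxidised and methylenated to become C1 with its methyl group.
5. Ring order: temporary δ-lactone (metathesis, later opened), temporary dioxolane, cyclohexene ring last; the four benzene rings are bought.

Abbreviations: MOM = CH2OCH3; ArP = 2,4-bis(methoxymethoxy)phenyl; ArK = 2,6-bis(methoxymethoxy)-3-(2-methyl-1,3-dioxolan-2-yl)phenyl; ArA = 3-acetyl-2,6-bis(methoxymethoxy)phenyl.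

Assumption: the two enantiopure alcohols ((S)-pent-4-en-2-ol, (R)-but-3-yn-2-ol) and 2,4-bis(methoxymethoxy)benzaldehyde are bought as such.

**Route**

Step 1
Reactants: 1 4-bromobenzene-1,3-diol
Product: 2 1-bromo-2,4-bis(methoxymethoxy)benzene
Conditions: MOMCl, i-Pr2NEt, CH2Cl2, 0 → 25 °C
Reagents that add atoms: chloromethyl methyl ether, COCCl
Why: Twofold O-alkylation (MOM ether formation) masks both phenols as base-stable acetals that also stabilise the later ortho-metalated arene.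

Step 2
Reactants: 3 (S)-pent-4-en-2-ol; 4 acryloyl chloride
Product: 5 (S)-pent-4-en-2-yl acrylate
Conditions: Et3N, CH2Cl2, 0 °C
Reagents that add atoms: none
Why: O-Acylation of the purchased secondary alcohol does not involve its stereocentre.

Step 3
Reactants: 5 (S)-pent-4-en-2-yl acrylate
Product: 6 (S)-6-methyl-5,6-dihydro-2H-pyran-2-one
Conditions: second-generation Grubbs catalyst RuCl2(=CHPh)(PCy3)(H2IMes) (3 mol %), CH2Cl2 (5 mM), 40 °C
Reagents that add atoms: none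
Why: Ring-closing metathesis of the acrylate/allyl diene gives the unsaturated δ-lactone (parasorbic acid) with loss of ethene and leaves the stereocentre untouched.

Step 4
Reactants: 2 1-bromo-2,4-bis(methoxymethoxy)benzene; 6 (S)-6-methyl-5,6-dihydro-2H-pyran-2-one
Product: 8 (4S,6S)-4-ArP-6-methyltetrahydro-2H-pyran-2-one, via aryl Grignard reagent 7 (not isolated)
Conditions: 2, Mg, THF, 40 °C; then CuBr·SMe2 (10 mol %), 6, THF, −40 °C; H2O
Reagents that add atoms: none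
Why: Copper-catalysed conjugate addition of the aryl Grignard reagent takes place on the lactone face anti to the methyl group on lactone C6, so the purchased centre sets the new aryl-bearing centre trans (4S).

Step 5
Reactants: 8 (4S,6S)-4-ArP-6-methyltetrahydro-2H-pyran-2-one
Product: 10 (S)-3-ArP-5-oxohexanoic acid, via ammonium hydroxy carboxylate 9 (not isolated)
Conditions: n-Bu4NOH (1.0 equiv), THF–H2O, 25 °C; evaporate; Pr4N[RuO4] (5 mol %), N-methylmorpholine N-oxide, 4 Å sieves, CH2Cl2–MeCN, 25 °C; aq. HCl to pH 3, 0 °C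
Reagents that add atoms: tetrabutylammonium hydroxide, CCCC[N+](CCCC)(CCCC)CCCC.[OH-]
Why: Saponification followed by Ley–Griffith oxidation of the ammonium hydroxy carboxylate (which cannot relactonise) removes the carbinol centre after it has done its work and leaves the aryl-bearing centre untouched.

Step 6
Reactants: 10 (S)-3-ArP-5-oxohexanoic acid
Product: 11 (S)-3-ArP-5-methylhex-5-enoic acid
Conditions: Ph3PCH3Br, KOt-Bu (excess), THF, 0 → 25 °C; aq. HCl to pH 3
Reagents that add atoms: methyltriphenylphosphonium bromide, C[P+](c1ccccc1)(c1ccccc1)c1ccccc1.[Br-]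
Why: Wittig methylenation of the methyl ketone (the carboxylate is inert to the ylide) gives the methallyl group that becomes C6, C1 and the ring methyl.

Step 7
Reactants: 12 1-(2,4-dihydroxyphenyl)ethanone
Product: 13 1-(2,4-dihydroxy-3-iodophenyl)ethanone
Conditions: I2, HIO3, EtOH–H2O, 35 °C
Reagents that add atoms: iodine, [I][I]; iodic acid, O=I(=O)O
Why: Electrophilic aromatic iodination goes to the position flanked by both hydroxyl groups.

Step 8
Reactants: 13 1-(2,4-dihydroxy-3-iodophenyl)ethanone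
Product: 14 1-[3-iodo-2,4-bis(methoxymethoxy)phenyl]ethanone
Conditions: NaH, MOMCl, DMF, 0 → 25 °C
Reagents that add atoms: chloromethyl methyl ether, COCCl
Why: Williamson-type MOM protection through the sodium phenoxides also alkylates the chelated ortho hydroxyl group.

Step 9
Reactants: 14 1-[3-iodo-2,4-bis(methoxymethoxy)phenyl]ethanone
Product: 15 2-[3-iodo-2,4-bis(methoxymethoxy)phenyl]-2-methyl-1,3-dioxolane
Conditions: Me3SiOCH2CH2OSiMe3, Me3SiOTf (5 mol %), CH2Cl2, −78 → −20 °C; pyridine quench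
Reagents that add atoms: 1,2-bis(trimethylsilyloxy)ethane, C[Si](C)(C)OCCO[Si](C)(C)C
Why: Noyori ketalisation under cold aprotic conditions protects the acetyl group against the later amide base and aryllithium without cleaving the MOM ethers.

Step 10
Reactants: 15 2-[3-iodo-2,4-bis(methoxymethoxy)phenyl]-2-methyl-1,3-dioxolane; 16 (R)-but-3-yn-2-ol
Product: 17 (R)-4-ArK-but-3-yn-2-ol
Conditions: Pd(PPh3)2Cl2 (3 mol %), CuI (5 mol %), Et3N, THF, 50 °C
Reagents that add atoms: none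
Why: Sonogashira coupling joins the aryl iodide to the purchased alkynol without touching the carbinol centre.

Step 11
Reactants: 17 (R)-4-ArK-but-3-yn-2-ol
Product: 18 (R,E)-4-ArK-but-3-en-2-ol
Conditions: NaAlH2(OCH2CH2OMe)2, THF, 0 → 25 °C; H2O
Reagents that add atoms: none
Why: Hydroxyl-directed trans-hydroalumination of the propargylic alcohol followed by protonolysis gives only the (E)-allylic alcohol with the (R) centre retained.

Step 12
Reactants: 11 (S)-3-ArP-5-methylhex-5-enoic acid; 18 (R,E)-4-ArK-but-3-en-2-ol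
Product: 19 (R,E)-4-ArK-but-3-en-2-yl (S)-3-ArP-5-methylhex-5-enoate
Conditions: DCC, DMAP (cat.), CH2Cl2, 0 → 25 °C
Reagents that add atoms: none
Why: Steglich esterification under neutral conditions avoids ionisation of the electron-rich allylic alcohol, so both stereocentres are kept.

Step 13
Reactants: 19 (R,E)-4-ArK-but-3-en-2-yl (S)-3-ArP-5-methylhex-5-enoate
Product: 22 (2R,3S,E)-3-ArK-2-[(S)-1-ArP-3-methylbut-3-en-1-yl]hex-4-enoic acid, via silyl ketene acetal 20 (not isolated), via trimethylsilyl ester 21 (not isolated)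
Conditions: LiN(i-Pr)2 (1.3 equiv), THF–DMPU (3:1), −78 °C; Me3SiCl; −78 → 25 °C, 12 h; H2O (pH 5–6)
Reagents that add atoms: none
Why: The Ireland–Claisen [3,3]-sigmatropic rearrangement runs through a chair with the carbinol methyl equatorial, so the (R) carbinol centre is transferred to the new (3S) benzylic centre (ring C3), and the (Z)-silyl ketene acetal formed in THF–DMPU combined with the (E)-alkene gives the 2,3-syn (2R) centre (ring C4).

Step 14
Reactants: 22 (2R,3S,E)-3-ArK-2-[(S)-1-ArP-3-methylbut-3-en-1-yl]hex-4-enoic acid; 2 1-bromo-2,4-bis(methoxymethoxy)benzene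
Product: 25 (2R,3S,E)-3-ArA-1-ArP-2-[(S)-1-ArP-3-methylbut-3-en-1-yl]hex-4-en-1-one, via aryllithium 23 (not isolated), via dioxolane ketone 24 (not isolated)
Conditions: 2 (2.6 equiv), n-BuLi (2.5 equiv), THF, −78 °C; add 22, −78 → 0 °C; 1 M aq. HCl–THF, 0 °C, 30 min
Reagents that add atoms: water, O
Why: Addition of the aryllithium to the lithium carboxylate gives a gem-diolate that can neither over-add nor enolise and collapses to the aryl ketone on acidification, which also hydrolyses the labile dioxolane, with no stereocentre touched.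

Step 15
Reactants: 25 (2R,3S,E)-3-ArA-1-ArP-2-[(S)-1-ArP-3-methylbut-3-en-1-yl]hex-4-en-1-one
Product: 26 1-{3-[(1S,5S,6R)-6-[2,4-bis(methoxymethoxy)benzoyl]-5-ArP-3-methylcyclohex-2-en-1-yl]-2,4-bis(methoxymethoxy)phenyl}ethanone
Conditions: second-generation Grubbs catalyst RuCl2(=CHPh)(PCy3)(H2IMes) (5 mol %), toluene, 60 °C
Reagents that add atoms: none
Why: Ring-closing metathesis between the propenyl and methallyl groups closes the trisubstituted cyclohexene (C1=C2) with loss of propene and without touching the three stereocentres.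

Step 16
Reactants: 26 1-{3-[(1S,5S,6R)-6-[2,4-bis(methoxymethoxy)benzoyl]-5-ArP-3-methylcyclohex-2-en-1-yl]-2,4-bis(methoxymethoxy)phenyl}ethanone; 27 2,4-bis(methoxymethoxy)benzaldehyde
Product: 28 (E)-1-{3-[(1S,5S,6R)-6-[2,4-bis(methoxymethoxy)benzoyl]-5-ArP-3-methylcyclohex-2-en-1-yl]-2,4-bis(methoxymethoxy)phenyl}-3-ArP-prop-2-en-1-one
Conditions: KOH, EtOH–THF, 25 °C
Reagents that add atoms: none
Why: Claisen–Schmidt aldol condensation of the methyl ketone gives the (E)-enone, the only other enolisable site (the tertiary ring methine next to the aroyl group) being far more hindered.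

Step 17
Reactants: 28 (E)-1-{3-[(1S,5S,6R)-6-[2,4-bis(methoxymethoxy)benzoyl]-5-ArP-3-methylcyclohex-2-en-1-yl]-2,4-bis(methoxymethoxy)phenyl}-3-ArP-prop-2-en-1-one
Product: 29 (E)-1-{3-[(1S,5S,6R)-6-(2,4-dihydroxybenzoyl)-5-(2,4-dihydroxyphenyl)-3-methylcyclohex-2-en-1-yl]-2,4-dihydroxyphenyl}-3-(2,4-dihydroxyphenyl)prop-2-en-1-one (target)
Conditions: 3 M HCl, MeOH–THF, 40 °C
Reagents that add atoms: none
Why: Acid-catalysed acetal exchange with methanol removes all eight MOM groups as dimethoxymethane and leaves the stereocentres and both enones unchanged.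

**Compound list**

1 | 4-bromobenzene-1,3-diol | Oc1ccc(Br)c(O)c1 | starting material
2 | 1-bromo-2,4-bis(methoxymethoxy)benzene | COCOc1ccc(Br)c(OCOC)c1 | intermediate
3 | (S)-pent-4-en-2-ol | C[C@H](O)CC=C | starting material
4 | acryloyl chloride | C=CC(=O)Cl | starting material
5 | (S)-pent-4-en-2-yl acrylate | C[C@H](OC(=O)C=C)CC=C | intermediate
6 | (S)-6-methyl-5,6-dihydro-2H-pyran-2-one | C[C@H]1CC=CC(=O)O1 | intermediate
7 | [2,4-bis(methoxymethoxy)phenyl]magnesium bromide | COCOc1ccc([Mg]Br)c(OCOC)c1 | intermediate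
8 | (4S,6S)-4-ArP-6-methyltetrahydro-2H-pyran-2-one | O=C1C[C@@H](c2ccc(OCOC)cc2OCOC)C[C@H](C)O1 | intermediate
9 | tetrabutylammonium (3S,5S)-3-ArP-5-hydroxyhexanoate | CCCC[N+](CCCC)(CCCC)CCCC.[O-]C(=O)C[C@@H](c1ccc(OCOC)cc1OCOC)C[C@H](C)O | intermediate
10 | (S)-3-ArP-5-oxohexanoic acid | OC(=O)C[C@@H](c1ccc(OCOC)cc1OCOC)CC(C)=O | intermediate
11 | (S)-3-ArP-5-methylhex-5-enoic acid | OC(=O)C[C@@H](c1ccc(OCOC)cc1OCOC)CC(C)=C | intermediate
12 | 1-(2,4-dihydroxyphenyl)ethanone | CC(=O)c1ccc(O)cc1O | starting material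
13 | 1-(2,4-dihydroxy-3-iodophenyl)ethanone | CC(=O)c1ccc(O)c(I)c1O | intermediate
14 | 1-[3-iodo-2,4-bis(methoxymethoxy)phenyl]ethanone | CC(=O)c1ccc(OCOC)c(I)c1OCOC | intermediate
15 | 2-[3-iodo-2,4-bis(methoxymethoxy)phenyl]-2-methyl-1,3-dioxolane | CC1(c2ccc(OCOC)c(I)c2OCOC)OCCO1 | intermediate
16 | (R)-but-3-yn-2-ol | C[C@@H](O)C#C | starting material
17 | (R)-4-ArK-but-3-yn-2-ol | C[C@@H](O)C#Cc1c(OCOC)ccc(C2(C)OCCO2)c1OCOC | intermediate
18 | (R,E)-4-ArK-but-3-en-2-ol | C[C@@H](O)/C=C/c1c(OCOC)ccc(C2(C)OCCO2)c1OCOC | intermediate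
19 | (R,E)-4-ArK-but-3-en-2-yl (S)-3-ArP-5-methylhex-5-enoate | C[C@@H](OC(=O)C[C@@H](c1ccc(OCOC)cc1OCOC)CC(C)=C)/C=C/c1c(OCOC)ccc(C2(C)OCCO2)c1OCOC | intermediate
20 | (Z)-trimethylsilyl ketene acetal of 19 (silyloxy group cis to the C3 substituent) | C[C@@H](O/C(O[Si](C)(C)C)=C/[C@@H](c1ccc(OCOC)cc1OCOC)CC(C)=C)/C=C/c1c(OCOC)ccc(C2(C)OCCO2)c1OCOC | intermediate
21 | trimethylsilyl (2R,3S,E)-3-ArK-2-[(S)-1-ArP-3-methylbut-3-en-1-yl]hex-4-enoate | C/C=C/[C@H](c1c(OCOC)ccc(C2(C)OCCO2)c1OCOC)[C@H](C(=O)O[Si](C)(C)C)[C@@H](c1ccc(OCOC)cc1OCOC)CC(C)=C | intermediate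
22 | (2R,3S,E)-3-ArK-2-[(S)-1-ArP-3-methylbut-3-en-1-yl]hex-4-enoic acid | C/C=C/[C@H](c1c(OCOC)ccc(C2(C)OCCO2)c1OCOC)[C@H](C(=O)O)[C@@H](c1ccc(OCOC)cc1OCOC)CC(C)=C | intermediate
23 | [2,4-bis(methoxymethoxy)phenyl]lithium | COCOc1ccc([Li])c(OCOC)c1 | intermediate
24 | (2R,3S,E)-3-ArK-1-ArP-2-[(S)-1-ArP-3-methylbut-3-en-1-yl]hex-4-en-1-one | C/C=C/[C@H](c1c(OCOC)ccc(C2(C)OCCO2)c1OCOC)[C@H](C(=O)c1ccc(OCOC)cc1OCOC)[C@@H](c1ccc(OCOC)cc1OCOC)CC(C)=C | intermediate
25 | (2R,3S,E)-3-ArA-1-ArP-2-[(S)-1-ArP-3-methylbut-3-en-1-yl]hex-4-en-1-one | C/C=C/[C@H](c1c(OCOC)ccc(C(C)=O)c1OCOC)[C@H](C(=O)c1ccc(OCOC)cc1OCOC)[C@@H](c1ccc(OCOC)cc1OCOC)CC(C)=C | intermediate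
26 | 1-{3-[(1S,5S,6R)-6-[2,4-bis(methoxymethoxy)benzoyl]-5-ArP-3-methylcyclohex-2-en-1-yl]-2,4-bis(methoxymethoxy)phenyl}ethanone | CC1=C[C@H](c2c(OCOC)ccc(C(C)=O)c2OCOC)[C@H](C(=O)c2ccc(OCOC)cc2OCOC)[C@@H](c2ccc(OCOC)cc2OCOC)C1 | intermediate
27 | 2,4-bis(methoxymethoxy)benzaldehyde | COCOc1ccc(C=O)c(OCOC)c1 | starting material
28 | (E)-1-{3-[(1S,5S,6R)-6-[2,4-bis(methoxymethoxy)benzoyl]-5-ArP-3-methylcyclohex-2-en-1-yl]-2,4-bis(methoxymethoxy)phenyl}-3-ArP-prop-2-en-1-one | CC1=C[C@H](c2c(OCOC)ccc(C(=O)/C=C/c3ccc(OCOC)cc3OCOC)c2OCOC)[C@H](C(=O)c2ccc(OCOC)cc2OCOC)[C@@H](c2ccc(OCOC)cc2OCOC)C1 | intermediate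
29 | (E)-1-{3-[(1S,5S,6R)-6-(2,4-dihydroxybenzoyl)-5-(2,4-dihydroxyphenyl)-3-methylcyclohex-2-en-1-yl]-2,4-dihydroxyphenyl}-3-(2,4-dihydroxyphenyl)prop-2-en-1-one | CC1=C[C@H](c2c(O)ccc(C(=O)/C=C/c3ccc(O)cc3O)c2O)[C@H](C(=O)c2ccc(O)cc2O)[C@@H](c2ccc(O)cc2O)C1 | target

**Step count and risks**

Total steps: 17. Longest linear sequence: 11 steps (steps 2, 3, 4, 5, 6, 12, 13, 14, 15, 16, 17; the branch from 12 through steps 7–11 is equally long).

Step 13 (Ireland–Claisen). The risks are incomplete control of the ketene acetal geometry in THF–DMPU and slow bond formation at the hindered benzylic terminus. The fallback sets out from 15 and comes back at 22; it fixes the syn relationship through the alkene geometry instead of the solvent. Sonogashira coupling of 15 with commercial (S)-but-3-yn-2-ol gives (S)-4-ArK-but-3-yn-2-ol F1. Semihydrogenation (H2, Pd on CaCO3 poisoned with Pb(OAc)2, quinoline) gives (S,Z)-4-ArK-but-3-en-2-ol F2. Steglich esterification with 11 gives (S,Z)-4-ArK-but-3-en-2-yl (S)-3-ArP-5-methylhex-5-enoate F3. Enolisation with LiN(i-Pr)2 in THF alone and silylation give the kinetically preferred (E)-trimethylsilyl ketene acetal F4. Its chair rearrangement (aryl axial, carbinol methyl equatorial) leads through silyl ester 21 to the same acid 22.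

Step 14 (aryl ketone from the acid). The α,β-branched lithium carboxylate may be too hindered for the ortho-substituted aryllithium. The fallback sets out from 22 and comes back at 24. LiAlH4 reduction gives (2R,3S,E)-3-ArK-2-[(S)-1-ArP-3-methylbut-3-en-1-yl]hex-4-en-1-ol F5. Dess–Martin oxidation (NaHCO3 buffer) gives (2R,3S,E)-3-ArK-2-[(S)-1-ArP-3-methylbut-3-en-1-yl]hex-4-enal F6. Addition of aryllithium 23 at −78 °C gives (2R,3S,E)-1-ArP-3-ArK-2-[(S)-1-ArP-3-methylbut-3-en-1-yl]hex-4-en-1-ol F7 as both carbinol epimers. A second Dess–Martin oxidation gives dioxolane ketone 24, which the acid treatment of step 14 converts into 25.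

Step 17 (global deprotection). The free 2-hydroxychalcone, the phenol-flanked aryl ketone and the ring alkene are acid-sensitive (flavanone or flavylium formation, ketalisation, chroman formation). The fallback sets out from 26 and comes back at 29; it moves the acid step in front of chalcone formation and ends with mild base. HCl in MeOH on 26 gives 1-{3-[(1S,5S,6R)-6-(2,4-dihydroxybenzoyl)-5-(2,4-dihydroxyphenyl)-3-methylcyclohex-2-en-1-yl]-2,4-dihydroxyphenyl}ethanone F8. Ac2O, pyridine and DMAP give its hexaacetate F9. 2,4-Dihydroxybenzaldehyde and Ac2O give 2,4-diacetoxybenzaldehyde F10. BF3·OEt2-mediated Claisen–Schmidt condensation of F9 with F10 (conditions that tolerate aryl acetates) gives the octaacetate of the target F11. K2CO3 in MeOH at 0 °C removes the acetates and gives 29.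

**Further compounds**

F1 | step 13 | (S)-4-ArK-but-3-yn-2-ol | C[C@H](O)C#Cc1c(OCOC)ccc(C2(C)OCCO2)c1OCOC
F2 | step 13 | (S,Z)-4-ArK-but-3-en-2-ol | C[C@H](O)/C=C\c1c(OCOC)ccc(C2(C)OCCO2)c1OCOC
F3 | step 13 | (S,Z)-4-ArK-but-3-en-2-yl (S)-3-ArP-5-methylhex-5-enoate | C[C@H](OC(=O)C[C@@H](c1ccc(OCOC)cc1OCOC)CC(C)=C)/C=C\c1c(OCOC)ccc(C2(C)OCCO2)c1OCOC
F4 | step 13 | (E)-trimethylsilyl ketene acetal of F3 | C[C@H](O/C(O[Si](C)(C)C)=C\[C@@H](c1ccc(OCOC)cc1OCOC)CC(C)=C)/C=C\c1c(OCOC)ccc(C2(C)OCCO2)c1OCOC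
F5 | step 14 | (2R,3S,E)-3-ArK-2-[(S)-1-ArP-3-methylbut-3-en-1-yl]hex-4-en-1-ol | C/C=C/[C@H](c1c(OCOC)ccc(C2(C)OCCO2)c1OCOC)[C@H](CO)[C@@H](c1ccc(OCOC)cc1OCOC)CC(C)=C
F6 | step 14 | (2R,3S,E)-3-ArK-2-[(S)-1-ArP-3-methylbut-3-en-1-yl]hex-4-enal | C/C=C/[C@H](c1c(OCOC)ccc(C2(C)OCCO2)c1OCOC)[C@H](C=O)[C@@H](c1ccc(OCOC)cc1OCOC)CC(C)=C
F7 | step 14 | (2R,3S,E)-1-ArP-3-ArK-2-[(S)-1-ArP-3-methylbut-3-en-1-yl]hex-4-en-1-ol (both C1 epimers) | C/C=C/[C@H](c1c(OCOC)ccc(C2(C)OCCO2)c1OCOC)[C@H](C(O)c1ccc(OCOC)cc1OCOC)[C@@H](c1ccc(OCOC)cc1OCOC)CC(C)=C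
F8 | step 17 | 1-{3-[(1S,5S,6R)-6-(2,4-dihydroxybenzoyl)-5-(2,4-dihydroxyphenyl)-3-methylcyclohex-2-en-1-yl]-2,4-dihydroxyphenyl}ethanone | CC1=C[C@H](c2c(O)ccc(C(C)=O)c2O)[C@H](C(=O)c2ccc(O)cc2O)[C@@H](c2ccc(O)cc2O)C1
F9 | step 17 | hexaacetate of F8 | CC1=C[C@H](c2c(OC(C)=O)ccc(C(C)=O)c2OC(C)=O)[C@H](C(=O)c2ccc(OC(C)=O)cc2OC(C)=O)[C@@H](c2ccc(OC(C)=O)cc2OC(C)=O)C1
F10 | step 17 | 2,4-diacetoxybenzaldehyde | CC(=O)Oc1ccc(C=O)c(OC(C)=O)c1
F11 | step 17 | octaacetate of 29 | CC1=C[C@H](c2c(OC(C)=O)ccc(C(=O)/C=C/c3ccc(OC(C)=O)cc3OC(C)=O)c2OC(C)=O)[C@H](C(=O)c2ccc(OC(C)=O)cc2OC(C)=O)[C@@H](c2ccc(OC(C)=O)cc2OC(C)=O)C1
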